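**Plan**
1. Retrosynthesis: add back a C4=C5 double bond and put benzyl carbonates on both phenol oxygens (one hydrogenation removes both helpers); cut C6–C7, the bond from the carbinol carbon to its CH2 neighbour, by a retro carbonyl-ene reaction into 2-oxoheptanal and a terminal olefin; cut the aryl–C1 bond into an aryl Grignard reagent and (R)-1,2-epoxyhex-5-ene.
2. Enabling feature: the acyloin C7(OH)–C8(=O) is the ene adduct of a 1,2-dicarbonyl compound, whose adjacent aldehyde and ketone oxygens chelate a chiral divalent copper Lewis acid. The unfunctionalised C3–C6 chain can carry the C4=C5 olefin that the ene reaction leaves behind, and the resorcinol ring, the only ring, is made electron-poor for that step.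
3. Forward order: aryl–C1 bond (epoxide opening), C2 acetate, silyl-to-carbonate exchange on the ring, C6–C7 bond (ene union of the two fragments), then one hydrogenation that saturates C4=C5 and frees the phenols.
4. Stereochemistry: C2 is carried unchanged from the commercial (R)-epoxide; C7 is set by the chiral copper bis(oxazoline) catalyst in the ene reaction.

Key step: step 6

Remark: locants are those of the tridecane chain of the target (C1 benzylic CH2, C2 acetoxy carbon, C7 carbinol carbon, C8 ketone carbon). The sense of induction at C7 is assigned by analogy with glyoxylate enophiles and would be confirmed on 12 before step 7.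

**Step 1**
Reactants: 1 5-bromobenzene-1,3-diol
Product: 2 1-bromo-3,5-bis[(tert-butyldimethylsilyl)oxy]benzene
Conditions: TBSCl (2.3 equiv), imidazole, DMF, rt
Reagents that add atoms: tert-butyldimethylsilyl chloride, CC(C)(C)[Si](C)(C)Cl
Why: Imidazole-promoted silyl ether formation masks both acidic phenols so that the aryl bromide can be converted into a Grignard reagent; no stereocentre is involved.

**Step 2**
Reactants: 2 1-bromo-3,5-bis[(tert-butyldimethylsilyl)oxy]benzene; 3 (R)-2-(but-3-en-1-yl)oxirane [(R)-1,2-epoxyhex-5-ene]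
Product: 5 (2R)-1-{3,5-bis[(tert-butyldimethylsilyl)oxy]phenyl}hex-5-en-2-ol, via aryl Grignard reagent 4 (not isolated)
Conditions: Mg, THF, 50 °C; then CuBr·SMe2 (10 mol %), 3, THF, −30 → 0 °C; aq. NH4Cl
Reagents that add atoms: magnesium, [Mg] (retained only in intermediate 4)
Why: Copper-catalysed Grignard opening of a terminal epoxide takes place by SN2 attack at the unsubstituted ring carbon, so the C–O stereocentre of 3 is not touched and becomes C2 with unchanged configuration (descriptor still R).

**Step 3**
Reactants: 5 (2R)-1-{3,5-bis[(tert-butyldimethylsilyl)oxy]phenyl}hex-5-en-2-ol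
Product: 6 (2R)-1-{3,5-bis[(tert-butyldimethylsilyl)oxy]phenyl}hex-5-en-2-yl acetate
Conditions: Ac2O, pyridine, DMAP (cat.), CH2Cl2, 0 °C → rt
Reagents that add atoms: acetic anhydride, CC(=O)OC(C)=O
Why: DMAP-catalysed O-acylation installs the acetate of the target while the C2 hydroxyl is the only free one, with retention because the C–O bond is not broken.

**Step 4**
Reactants: 6 (2R)-1-{3,5-bis[(tert-butyldimethylsilyl)oxy]phenyl}hex-5-en-2-yl acetate
Product: 8 (2R)-1-{3,5-bis[(benzyloxycarbonyl)oxy]phenyl}hex-5-en-2-yl acetate, via diphenol 7 (not isolated)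
Conditions: TBAF (2.2 equiv), THF, 0 °C; then CbzCl (3 equiv), 0 °C → rt
Reagents that add atoms: benzyl chloroformate, O=C(Cl)OCc1ccccc1
Why: Fluoride cleaves the aryl silyl ethers within minutes and the phenoxides so formed are acylated in the same flask (carbonate formation), which should leave the alkyl acetate and the olefin alone and turns the electron-rich resorcinol ring into an electron-poor bis(carbonate) for the key step.

**Step 5**
Reactants: 9 oct-1-en-3-one
Product: 11 2-oxoheptanal, via ozonide 10 (not isolated)
Conditions: O3, CH2Cl2, −78 °C; then Me2S, −78 °C → rt; distillation at reduced pressure, used at once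
Reagents that add atoms: ozone, [O-][O+]=O
Why: Ozonolysis with reductive work-up cleaves the vinyl C=C of the enone to the aldehyde and formaldehyde, the electron-poor olefin fragmenting so that the carbonyl oxide sits on the CH2 carbon, and distillation should give the monomeric alkylglyoxal free of water.

**Step 6**
Reactants: 8 (2R)-1-{3,5-bis[(benzyloxycarbonyl)oxy]phenyl}hex-5-en-2-yl acetate; 11 2-oxoheptanal
Product: 12 (2R,4E,7R)-1-{3,5-bis[(benzyloxycarbonyl)oxy]phenyl}-7-hydroxy-8-oxotridec-4-en-2-yl acetate
Conditions: [Cu((R,R)-tBu-box)](SbF6)2 (10 mol %; from CuCl2, AgSbF6 and 2,2′-(propane-2,2-diyl)bis[(4R)-4-tert-butyl-4,5-dihydro-1,3-oxazole]), 11 (3 equiv), 4 Å MS, CH2Cl2, 0 °C → rt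
Reagents that add atoms: none
Why: The s-cis 1,2-dicarbonyl of 11 chelates the square-planar divalent copper centre through its aldehyde and ketone oxygens, and the terminal olefin carbon C6 of 8 then bonds to the activated aldehyde carbon C7 while an allylic hydrogen of C4 passes to the aldehyde oxygen in a concerted, asynchronous six-centre transition state, the double bond moving to C4=C5 (carbonyl-ene reaction). The closest known reaction type is the copper bis(oxazoline)-catalysed enantioselective glyoxylate-ene reaction, which accepts monosubstituted olefins, together with Lewis-acid-catalysed ene reactions of glyoxals; no ring is closed. The new stereocentre C7 is set by the catalyst, whose tert-butyl groups leave one face of the chelated aldehyde open; the (R,R)-ligand is chosen as the mirror image of the complex that gives (S)-α-hydroxy esters from glyoxylate, so the (7R)-ketol is expected, and the distant C2 centre should exert no influence. The step needs aldehyde-over-ketone selectivity (secured by the higher electrophilicity and smaller size of the CHO group), bonding at the terminal olefin carbon (secured because the internal carbon carries the developing positive charge) and olefin-over-arene selectivity (secured by the two carbonate groups, which make the ring too electron-poor for Friedel–Crafts hydroxyalkylation). The geometry of the new olefin is immaterial because step 7 removes it.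

**Step 7**
Reactants: 12 (2R,4E,7R)-1-{3,5-bis[(benzyloxycarbonyl)oxy]phenyl}-7-hydroxy-8-oxotridec-4-en-2-yl acetate
Product: 13 (2R,7R)-1-(3,5-dihydroxyphenyl)-7-hydroxy-8-oxotridecan-2-yl acetate
Conditions: H2 (1 atm), 10% Pd/C, EtOAc, rt
Reagents that add atoms: none
Why: Heterogeneous hydrogenation should saturate the C4=C5 olefin left by the ene reaction and hydrogenolyse both benzyl carbonates (benzylic C–O cleavage, then loss of CO2), while the aliphatic ketone, the free carbinol and the acetate are inert under these neutral conditions, so both stereocentres pass unchanged into the target.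

**Compound list**
1 | 5-bromobenzene-1,3-diol | Oc1cc(O)cc(Br)c1 | starting material
2 | 1-bromo-3,5-bis[(tert-butyldimethylsilyl)oxy]benzene | CC(C)(C)[Si](C)(C)Oc1cc(Br)cc(O[Si](C)(C)C(C)(C)C)c1 | intermediate
3 | (R)-2-(but-3-en-1-yl)oxirane | C=CCC[C@@H]1CO1 | starting material
4 | {3,5-bis[(tert-butyldimethylsilyl)oxy]phenyl}magnesium bromide | CC(C)(C)[Si](C)(C)Oc1cc([Mg]Br)cc(O[Si](C)(C)C(C)(C)C)c1 | intermediate
5 | (2R)-1-{3,5-bis[(tert-butyldimethylsilyl)oxy]phenyl}hex-5-en-2-ol | C=CCC[C@H](Cc1cc(O[Si](C)(C)C(C)(C)C)cc(O[Si](C)(C)C(C)(C)C)c1)O | intermediate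
6 | (2R)-1-{3,5-bis[(tert-butyldimethylsilyl)oxy]phenyl}hex-5-en-2-yl acetate | C=CCC[C@H](Cc1cc(O[Si](C)(C)C(C)(C)C)cc(O[Si](C)(C)C(C)(C)C)c1)OC(C)=O | intermediate
7 | (2R)-1-(3,5-dihydroxyphenyl)hex-5-en-2-yl acetate (present as its bis(tetrabutylammonium) phenoxide) | C=CCC[C@H](Cc1cc(O)cc(O)c1)OC(C)=O | intermediate
8 | (2R)-1-{3,5-bis[(benzyloxycarbonyl)oxy]phenyl}hex-5-en-2-yl acetate | C=CCC[C@H](Cc1cc(OC(=O)OCc2ccccc2)cc(OC(=O)OCc2ccccc2)c1)OC(C)=O | intermediate
9 | oct-1-en-3-one | C=CC(=O)CCCCC | starting material
10 | 1-(1,2,4-trioxolan-3-yl)hexan-1-one (racemic) | CCCCCC(=O)C1OCOO1 | intermediate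
11 | 2-oxoheptanal | CCCCCC(=O)C=O | intermediate
12 | (2R,4E,7R)-1-{3,5-bis[(benzyloxycarbonyl)oxy]phenyl}-7-hydroxy-8-oxotridec-4-en-2-yl acetate | CCCCCC(=O)[C@H](O)C/C=C/C[C@H](Cc1cc(OC(=O)OCc2ccccc2)cc(OC(=O)OCc2ccccc2)c1)OC(C)=O | intermediate
13 | (2R,7R)-1-(3,5-dihydroxyphenyl)-7-hydroxy-8-oxotridecan-2-yl acetate | CCCCCC(=O)[C@H](O)CCCC[C@H](Cc1cc(O)cc(O)c1)OC(C)=O | target

**Step count**
Total steps: 7. Longest linear sequence: 6 (steps 1, 2, 3, 4, 6, 7); step 5 is a one-step side branch.

**Steps most likely to fail**

Step 6. The monosubstituted olefin may be too weak an ene donor for the copper-bound alkylglyoxal. Self-condensation or oligomerisation of the glyoxal, sequestration of the catalyst by the chelating ketol product, or eroded facial selectivity could then take over. The fallback keeps the C6–C7 disconnection but makes C6 a nucleophile by hydrometalation and sets C7 by a catalytic asymmetric organozinc addition. It sets out from 6 and rejoins the route at 13. 2-Methylideneheptanal F1 would be prepared from heptanal, aqueous formaldehyde and pyrrolidinium propionate (Mannich-type α-methylenation). Hydroboration of the terminal olefin of 6 with Et2BH, followed by boron–zinc exchange with Et2Zn, should give bis{(5R)-5-acetoxy-6-[3,5-bis(tert-butyldimethylsilyloxy)phenyl]hexyl}zinc F2. Addition of F2 to F1 in toluene at −20 °C under Ti(OiPr)4 and catalytic (1S,2S)-N,N′-bis(trifluoromethylsulfonyl)cyclohexane-1,2-diamine should give (2R,7R)-1-{3,5-bis[(tert-butyldimethylsilyl)oxy]phenyl}-7-hydroxy-8-methylidenetridecan-2-yl acetate F3; the (1S,2S)-ligand is chosen as the mirror image of the one that delivers (S)-carbinols. Ozonolysis of the 1,1-disubstituted olefin of F3 (O3, CH2Cl2–MeOH, −78 °C, dye end point; then Me2S) should unveil the ketone and give (2R,7R)-1-{3,5-bis[(tert-butyldimethylsilyl)oxy]phenyl}-7-hydroxy-8-oxotridecan-2-yl acetate F4. HF·pyridine in THF would then remove the two aryl silyl ethers to give 13.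

Step 5. Carbonyl oxide intermediates next to the ketone may rearrange and over-oxidise the chain, and the glyoxal may hydrate or oligomerise during isolation. The fallback avoids ozonides altogether; it sets out from 9 and rejoins the route at 11. Dihydroxylation of 9 (OsO4 cat., N-methylmorpholine N-oxide, acetone–water) should give racemic 1,2-dihydroxyoctan-3-one F5. Anhydrous glycol cleavage of F5 with Pb(OAc)4 in CH2Cl2 at 0 °C, filtration and distillation should then deliver 11.

Step 7. Palladium hydride may move the C4=C5 double bond toward C7 before it is saturated; redox isomerisation of the resulting allylic alcohol would give a 7,8-diketone and destroy the C7 stereocentre. The fallback separates the two events so that no metal hydride meets the olefin; it sets out from 12 and rejoins the route at 13. Diimide generated from dipotassium azodicarboxylate and AcOH in MeOH–CH2Cl2 (0 °C → rt) should reduce the olefin to (2R,7R)-1-{3,5-bis[(benzyloxycarbonyl)oxy]phenyl}-7-hydroxy-8-oxotridecan-2-yl acetate F6. A short hydrogenolysis of F6 (H2, Pd/C, EtOAc) would then cleave the two benzyl carbonates to give 13.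

**Further compounds**
F1 | step 6 | 2-methylideneheptanal | CCCCCC(=C)C=O
F2 | step 6 | bis{(5R)-5-acetoxy-6-[3,5-bis(tert-butyldimethylsilyloxy)phenyl]hexyl}zinc | CC(=O)O[C@@H](Cc1cc(O[Si](C)(C)C(C)(C)C)cc(O[Si](C)(C)C(C)(C)C)c1)CCCC[Zn]CCCC[C@H](Cc1cc(O[Si](C)(C)C(C)(C)C)cc(O[Si](C)(C)C(C)(C)C)c1)OC(C)=O
F3 | step 6 | (2R,7R)-1-{3,5-bis[(tert-butyldimethylsilyl)oxy]phenyl}-7-hydroxy-8-methylidenetridecan-2-yl acetate | CCCCCC(=C)[C@H](O)CCCC[C@H](Cc1cc(O[Si](C)(C)C(C)(C)C)cc(O[Si](C)(C)C(C)(C)C)c1)OC(C)=O
F4 | step 6 | (2R,7R)-1-{3,5-bis[(tert-butyldimethylsilyl)oxy]phenyl}-7-hydroxy-8-oxotridecan-2-yl acetate | CCCCCC(=O)[C@H](O)CCCC[C@H](Cc1cc(O[Si](C)(C)C(C)(C)C)cc(O[Si](C)(C)C(C)(C)C)c1)OC(C)=O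
F5 | step 5 | 1,2-dihydroxyoctan-3-one (racemic) | CCCCCC(=O)C(O)CO
F6 | step 7 | (2R,7R)-1-{3,5-bis[(benzyloxycarbonyl)oxy]phenyl}-7-hydroxy-8-oxotridecan-2-yl acetate | CCCCCC(=O)[C@H](O)CCCC[C@H](Cc1cc(OC(=O)OCc2ccccc2)cc(OC(=O)OCc2ccccc2)c1)OC(C)=O
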